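**Retrosynthetic overview**

1. Target 12 is the 33-membered lactone of 32-hydroxydotriacontanoic acid (C1 = lactone carbonyl carbon, C32 = OCH2). It has one ring and no stereocentre, and the ring is formed once, in step 5.
2. Enabling feature: ring atoms C27–C28–C29–C30 are four unbranched, unsubstituted CH2 groups, with C29 four carbons from the ring oxygen (O–C32–C31–C30–C29). This stretch can therefore be carried as a conjugated diyne C27≡C28–C29≡C30 and erased by hydrogenation at the end.
3. Key disconnection: the C28–C29 sp–sp bond, made far from the ester by intramolecular oxidative (Eglinton) coupling of the two terminal alkynes of but-3-yn-1-yl octacos-27-ynoate 10.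
4. Ester 10 comes from but-3-yn-1-ol (ring O and C32–C29) and octacos-27-ynoic acid 8 (C1–C28). Acid 8 comes from dec-9-yn-1-ol and 1-bromooctadecane by alkynide alkylation, an alkyne zipper over 18 positions to the chain end, and Jones oxidation.
5. Last step: exhaustive hydrogenation of the macrocyclic diyne 11 to 12.

Key step: step 5

**Route**

Step 1
Reactants: 1 dec-9-yn-1-ol; 2 1-bromooctadecane
Product: 4 octacos-9-yn-1-ol, via dilithium alkoxide-alkynide 3 (not isolated)
Conditions: n-BuLi (2.1 equiv), THF/DMPU, −40 → 0 °C; then 2, 0 → 40 °C; H2O
Reagents that add atoms: none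
Why: Double deprotonation gives the lithium alkoxide–alkynide, whose carbon terminus is much the better nucleophile in THF/DMPU and should displace the primary bromide by SN2 (alkylation of an alkynol dianion); no stereocentre is formed.

Step 2
Reactants: 4 octacos-9-yn-1-ol
Product: 6 octacos-27-yn-1-ol, via dipotassium alkoxide-alkynide 5 (not isolated)
Conditions: KH (5 equiv), H2N(CH2)3NH2, 20 °C; then 4 in THF, 20 → 45 °C; H2O, 0 °C
Reagents that add atoms: none
Why: Alkyne zipper reaction: potassium 3-aminopropylamide, made from KH and the diamine, should move the triple bond along the unbranched chain by repeated propargyl–allenyl proton shifts until it is trapped irreversibly at the only free chain end as the potassium alkynide 5, an isomerization with precedent for long-chain alkynols.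

Step 3
Reactants: 6 octacos-27-yn-1-ol
Product: 8 octacos-27-ynoic acid, via octacos-27-ynal 7 (not isolated)
Conditions: CrO3, H2SO4, H2O, acetone/CH2Cl2, 0 → 20 °C
Reagents that add atoms: water, O (from the aqueous Jones reagent; the second carboxyl oxygen enters through the hydrate of aldehyde 7; chromium trioxide, O=[Cr](=O)=O, is the oxidant and exchanges oxygen with this water)
Why: Jones oxidation with hexavalent chromium should take the primary alcohol through the aldehyde hydrate to the acid, while the terminal alkyne is inert to the reagent.

Step 4
Reactants: 8 octacos-27-ynoic acid; 9 but-3-yn-1-ol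
Product: 10 but-3-yn-1-yl octacos-27-ynoate
Conditions: DCC (1.2 equiv), DMAP (0.1 equiv), CH2Cl2/THF, 0 → 30 °C
Reagents that add atoms: none
Why: Steglich esterification: DCC activates the acid as the O-acylisourea and DMAP transfers the acyl group to the unhindered primary alcohol under neutral conditions that leave both terminal alkynes untouched.

Step 5
Reactants: 10 but-3-yn-1-yl octacos-27-ynoate
Product: 11 oxacyclotritriaconta-28,30-diyn-2-one
Conditions: Cu(OAc)2 (8 equiv), pyridine/MeCN (4:1), 60 °C, syringe-pump addition of 10 over 24 h (final 1 mM); aq. NH4Cl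
Reagents that add atoms: none
Why: Eglinton oxidative coupling (Glaser family): pyridine-assisted cupration of both terminal alkynes gives copper alkynides, and divalent copper oxidises the pair to the C28–C29 sp–sp bond with release of monovalent copper; the closest known reaction type is the oxidative macrocyclization of ester-linked α,ω-diynes to macrocyclic 1,3-diyne lactones. The 33-membered ring is closed head-to-tail by this end-to-end coupling, both triple bonds ending up endocyclic as a strain-free linear rod (C26 to C31) in a ring spanned by 25 methylene groups. No stereocentre is formed. The selectivity needed is intra- over intermolecular coupling; it is secured by pseudo-high dilution (slow addition into excess Cu(OAc)2) and, in the substrate, by exactly two terminal alkynes joined through a long flexible tether that carries no other copper-reactive group. The ring oxygen is homopropargylic, not propargylic, so C–O cleavage is not expected here or in the hydrogenation that follows.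

Step 6
Reactants: 11 oxacyclotritriaconta-28,30-diyn-2-one
Product: 12 oxacyclotritriacontan-2-one
Conditions: H2 (3 bar), 10% Pd/C, EtOAc/THF, 25 °C
Reagents that add atoms: none
Why: Exhaustive heterogeneous hydrogenation on Pd/C should saturate the conjugated diyne with four equivalents of H2, while the lactone is inert and no stereocentre is involved.

**Compound list**

1 | dec-9-yn-1-ol | C#CCCCCCCCCO | starting material
2 | 1-bromooctadecane | CCCCCCCCCCCCCCCCCCBr | starting material
3 | dilithium 10-oxidodec-1-yn-1-ide (dilithium alkoxide-alkynide of 1) | [Li+].[Li+].[C-]#CCCCCCCCC[O-] | intermediate (not isolated)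
4 | octacos-9-yn-1-ol | CCCCCCCCCCCCCCCCCCC#CCCCCCCCCO | intermediate
5 | dipotassium 28-oxidooctacos-1-yn-1-ide (dipotassium alkoxide-alkynide of 6) | [K+].[K+].[C-]#CCCCCCCCCCCCCCCCCCCCCCCCCCC[O-] | intermediate (not isolated)
6 | octacos-27-yn-1-ol | C#CCCCCCCCCCCCCCCCCCCCCCCCCCCO | intermediate
7 | octacos-27-ynal | C#CCCCCCCCCCCCCCCCCCCCCCCCCCC=O | intermediate (not isolated)
8 | octacos-27-ynoic acid | C#CCCCCCCCCCCCCCCCCCCCCCCCCCC(=O)O | intermediate
9 | but-3-yn-1-ol | C#CCCO | starting material
10 | but-3-yn-1-yl octacos-27-ynoate | C#CCCOC(=O)CCCCCCCCCCCCCCCCCCCCCCCCCC#C | intermediate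
11 | oxacyclotritriaconta-28,30-diyn-2-one | O=C1CCCCCCCCCCCCCCCCCCCCCCCCCC#CC#CCCO1 | intermediate
12 | oxacyclotritriacontan-2-one | O=C1CCCCCCCCCCCCCCCCCCCCCCCCCCCCCCCO1 | target

**Step count**

Total step count: 6. Longest linear sequence: 6 steps (1 → 4 → 6 → 8 → 10 → 11 → 12).

**Steps most likely to fail**

Step 5 (ring closure). Intermolecular oxidative coupling (head-to-head, tail-to-tail and head-to-tail) may outrun ring closure and consume 10 irreversibly as linear and cyclic oligomers. The fallback sets out from 8 (with 9 as the source of the four-carbon alcohol) and comes back to the route at 12. It makes the C28–C29 bond intermolecularly and closes the ring at the ester instead. Alcohol 9 would be brominated at the alkyne terminus (NBS, cat. AgNO3, acetone, 20 °C) to 4-bromobut-3-yn-1-ol F1. Cadiot–Chodkiewicz coupling of F1 with acid 8 (cat. CuCl, NH2OH·HCl, aq. n-BuNH2, MeOH/THF, 0 → 20 °C) should give 32-hydroxydotriaconta-27,29-diynoic acid F2 in a defined head-to-tail sense. Hydrogenation (H2, Pd/C, THF/MeOH, 40 °C) would give 32-hydroxydotriacontanoic acid F3. Yamaguchi macrolactonization would then close the 33-membered ring to 12: 2,4,6-trichlorobenzoyl chloride and Et3N in THF give the mixed 2,4,6-trichlorobenzoic anhydride F4, which is added slowly to DMAP in toluene at reflux (1 mM).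

Step 2 (alkyne zipper). Migration over 18 positions may stall because the long-chain potassium alkoxide dissolves poorly in the diamine, leaving positional alkyne and allene isomers that are hard to separate. The fallback sets out from 3 (made from 1 as in step 1) and comes back to the route at 12. It installs the terminal alkyne by substitution instead of isomerization and carries the internal triple bonds along, since the Eglinton step couples only terminal alkynes and the last step saturates everything. Dianion 3 would be alkylated with 1,10-dibromodecane (4 equiv, THF/DMPU) to 20-bromoicos-9-yn-1-ol F5. F5, as its lithium alkoxide, would be treated with lithium octa-1,7-diyn-1-ide F6 (from excess octa-1,7-diyne and n-BuLi, THF/DMPU, 0 → 40 °C) to give octacosa-9,21,27-triyn-1-ol F7. Jones oxidation, through octacosa-9,21,27-triynal F8, would give octacosa-9,21,27-triynoic acid F9. DCC/DMAP esterification with 9 would give but-3-yn-1-yl octacosa-9,21,27-triynoate F10. Eglinton coupling under the conditions of step 5 should give oxacyclotritriaconta-10,22,28,30-tetrayn-2-one F11, and hydrogenation (H2, Pd/C) would give 12.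

Step 1 (alkynide alkylation). The sparingly soluble dilithio species may aggregate, so that C-alkylation is slow and elimination of HBr from 2 or O-alkylation competes. The fallback sets out from 2 and comes back to the route at 4. It reverses the roles of the fragments so that the nucleophile carries no alkoxide. Bromide 2 would be treated with lithium acetylide–ethylenediamine complex (DMSO, 20 °C) to give icos-1-yne F12. Deprotonation of F12 (n-BuLi, THF/DMPU) and alkylation with 2-[(8-bromooctyl)oxy]oxane F13 (from 8-bromooctan-1-ol, 3,4-dihydro-2H-pyran and cat. pyridinium p-toluenesulfonate) should give 2-(octacos-9-yn-1-yloxy)oxane F14. Acidic methanolysis (cat. p-TsOH, MeOH/THF) would release 4.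

Further compounds
F1 | step 5 | 4-bromobut-3-yn-1-ol | BrC#CCCO
F2 | step 5 | 32-hydroxydotriaconta-27,29-diynoic acid | OCCC#CC#CCCCCCCCCCCCCCCCCCCCCCCCCCC(=O)O
F3 | step 5 | 32-hydroxydotriacontanoic acid | OCCCCCCCCCCCCCCCCCCCCCCCCCCCCCCCC(=O)O
F4 | step 5 | 32-hydroxydotriacontanoic 2,4,6-trichlorobenzoic anhydride | OCCCCCCCCCCCCCCCCCCCCCCCCCCCCCCCC(=O)OC(=O)c1c(Cl)cc(Cl)cc1Cl
F5 | step 2 | 20-bromoicos-9-yn-1-ol | OCCCCCCCCC#CCCCCCCCCCCBr
F6 | step 2 | lithium octa-1,7-diyn-1-ide | [Li+].[C-]#CCCCCC#C
F7 | step 2 | octacosa-9,21,27-triyn-1-ol | OCCCCCCCCC#CCCCCCCCCCCC#CCCCCC#C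
F8 | step 2 | octacosa-9,21,27-triynal | O=CCCCCCCCC#CCCCCCCCCCCC#CCCCCC#C
F9 | step 2 | octacosa-9,21,27-triynoic acid | OC(=O)CCCCCCCC#CCCCCCCCCCCC#CCCCCC#C
F10 | step 2 | but-3-yn-1-yl octacosa-9,21,27-triynoate | C#CCCOC(=O)CCCCCCCC#CCCCCCCCCCCC#CCCCCC#C
F11 | step 2 | oxacyclotritriaconta-10,22,28,30-tetrayn-2-one | O=C1CCCCCCCC#CCCCCCCCCCCC#CCCCCC#CC#CCCO1
F12 | step 1 | icos-1-yne | C#CCCCCCCCCCCCCCCCCCCC
F13 | step 1 | 2-[(8-bromooctyl)oxy]oxane | BrCCCCCCCCOC1CCCCO1
F14 | step 1 | 2-(octacos-9-yn-1-yloxy)oxane | CCCCCCCCCCCCCCCCCCC#CCCCCCCCCOC1CCCCO1
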